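Atoms are numbered by their position in the target SMILES (ethyl CH3 = C1, lactone ring oxygen = O41). Compounds carry the numbers 1–56 fixed in the steps below.

## Analysis of the target

The target is a 21-membered macrolide (ring atoms C3–C6, C8, C9, C12–C14, C17, C19, C21, C23, C25, O26, C27, C31, C32, O34, C35, C36) carrying two small rings: the δ-lactone ring A (C3, C36, C35, C37, C39, O41), joined to the macrocycle at C3 and C35, and the 3(2H)-furanone ring B (C25, O26, C27, C28, C29). It has ten stereocentres: C3 (R), C9 (S), C14 (R), C17 (S), C19 (S), C21 (S), C23 (S), C25 (S), C35 (S) and C37 (S). Along the zigzag C14–C25 the relationships are 14,17-anti, 17,19-anti, 19,21-syn, 21,23-anti and 23,25-anti; on ring A the oxygen O34, the methyl C38 and the ethyl group lie on one face and the dienyl chain on the other; C9 is insulated by two methylene groups and must be set absolutely. The sensitive groups are C25–H (it enolises towards an aromatic hydroxyfuran, so C25 epimerises with base), the β-hydroxy ketone O24/C29, the O34 ester β to the ring-A carbonyl (E1cB), and the tertiary C–O centres C3 and C9 flanking the E,E-diene (ionisation by acid or by zerovalent palladium). The difficulty lies in the fully substituted C3, where ethyl must be told apart from alkenyl, in the polypropionate C14–C25, and in an end game that must stay neutral. The strategy rests on ring A: O41 sits between the carbonyl C39 and the fully substituted C3, so ring A is a cyclopentanone (C3, C36, C35, C37, C39) plus one oxygen atom, to be inserted by Baeyer–Villiger oxidation of cyclopentanone 12 to lactone 14. In the five-membered ring C3 is an enolate carbon that can be alkynylated on the face away from the C35 silyloxy group, and the alkyne, inert to peracid, later becomes the C4=C5 alkene.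

## Retrosynthetic reasoning

56 from 55. The last step only removes silicon (the C9 triethylsilyl ether and the O20/O24 di-tert-butylsilylene) with buffered fluoride, because the target tolerates neither base nor strong acid.

55 from 54. The C5–C6 σ-bond of the diene is cut. Both alkene geometries are fixed beforehand in an alkenylstannane and an alkenyl iodide, the coupling is neutral and creates no stereocentre, and the ring closes far from the hindered O34 ester.

54 from 16 and 53. The O34–C32 ester is cut, giving two fragments of comparable weight. The alkyne has to be turned into the stannane 16 before the ester is made, because a palladium/tin hydride system would also attack the alkenyl iodide of 53.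

16 from 15 from 14. The stannane comes from syn hydrostannation of the terminal alkyne, after removal of the silyl ether of 14 with acid, to which a stannane would be sensitive.

14 from 12 (key). O41 is removed, that is C3–O41 and C39–O41 are cut, leaving cyclopentanone 12. Forward, a peracid must insert oxygen on the quaternary side with retention at C3 while leaving alkyne and silyl ether alone.

12 from 10 from 7. The methyl C38 is introduced by enolate methylation with 8, which goes anti to the silyloxy group and gives the wrong epimer 10. Re-enolisation and kinetic protonation from the same open face turn it into the cis compound 12.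

7 from 4 and 5; 4 from 2 and 3; 2 from 1. The ethynyl group is put on the enolate 6 made by conjugate reduction of 4, anti to the silyloxy group. The ethyl group comes from a Negishi coupling of iodoenone 2, made from the purchasable enone 1.

53 from 52, 51, 49 (through 50). The acid comes from the primary alcohol, freed from its 4-methoxybenzyl ether. Ring B is opened at O26–C27 to the α′-hydroxy ynone 50, whose 5-endo-dig cycloisomerisation does not touch C25. 49 arises from aldehyde 44 and alkyne 46 by forming C28–C29.

44 from 43, 42, 41, 40, 39. The O26/C29 diol is unmasked from an acetonide while O20/O24 stay tied in a silylene, and the primary position alone is oxidised. 40 comes from 39 by hydroxyl-directed anti reduction at C19.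

39 from 35 and 37. C21–C23 is cut as an anti aldol between ethyl ketone 35 and the α-alkoxy aldehyde 37, which is cleaved from the mannitol derivative 36 and brings C25 from the chiral pool. The enolate geometry, the C17 centre and the aldehyde's own bias all favour the required isomer.

35 from 34, 32; 32 from 30 and 25. C14–C17 is cut as a second anti aldol, with the lactate-derived ketone 30 (from 26 via 27 and 29, with 28) as chiral propionate equivalent. Its benzoyloxy group is later removed reductively, which turns the auxiliary carbons into C21 and C22.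

25 from 24, 22, 21, 19, 18, 17. C9 is traced to the Sharpless epoxide 18 of geraniol 17. The derived epoxy chloride 19 is opened by base to a tertiary propargylic alcohol, methylated on the alkyne in the same flask to 21. Hydrozirconation–iodination gives the (E)-iodoalkene 24 and cleavage of the prenyl alkene frees C14 as the aldehyde 25.

## Alternatives that were turned down

Alternative 1: The bond cut is C23–C25. Forward, MgBr2·OEt2 would bind a C23 aldehyde, and a 3-triisopropylsilyloxyfuran unit held on the same chain through the O34 ester would attack it with C25. This would create the ring-B carbonyl, C23, C25 and the 21-membered ring at once, giving A1 (free C23 hydroxyl, C9 triethylsilyl ether, C19 4-methoxybenzyl ether).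
- For it: it is the most convergent plan, and the labile C25–H appears only at the very end. Chelation between the aldehyde and the C19 ether is the matched case for the 19,23-anti and 21,23-anti relationships.
- Against it: C25 is set in an open transition state inside a forming macrocycle, so the 23,25 relationship cannot be predicted. An enolisable α-chiral aldehyde and an acid- and oxidant-sensitive silyloxyfuran must be carried through ester and diene formation. The Lewis acid meets the ionisable C3 and C9 centres and then a free β-hydroxy ketone that can revert.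
- Comparison: on step count and on protecting C25 it is as strong or stronger. The chosen route offers instead acyclic, triply matched control of C21, C23 and C25 (step 22, C25 from 37) and a ring closure that makes no stereocentre.

Alternative 2: The bonds cut are C28–C29 and O–C27 of an isoxazole standing in for ring B. Forward, a C29 nitrile oxide, made from the aldoxime with PhI(OAc)2, would add to a terminal alkyne hanging from O34 as a but-3-ynoate, closing isoxazole and macrocycle together to give A2.
- For it: intramolecular nitrile oxide cycloadditions are dependable ring closures, the regiochemistry is right for a terminal alkyne, and C25 stays a robust silyl-protected carbinol until late. On the safety of C25 this plan is stronger.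
- Against it: after ring closure the N–O bond must be cleaved reductively, the enaminone hydrolysed and the diketone cyclodehydrated with acid, all beside the diene, the tertiary dienylic C–O bonds and the β-acyloxy lactone. The but-3-ynoate isomerises easily to an allenoate, and the oxidant meets the finished diene.
- Comparison: it needs three or four operations on the macrocycle against one (step 36) here. The chosen route offers instead a furanone formed on a fragment under neutral gold catalysis (step 31).

Alternative 3: The bond cut is C4–C5, as a triple bond. Forward, the alkylidyne [Mo(≡CC6H4OMe-4)(OSiPh3)3] with 5 Å molecular sieves would metathesise two methyl-capped alkynes with loss of a volatile alkyne, giving the macrocyclic enyne A3. A trans-selective semi-reduction would then give the diene.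
- For it: the ring closure is catalytic and tin-free, usually works at higher concentration than a Stille closure, and fits the same peracid-stable alkynyl lactone. On these points it is as strong or stronger.
- Against it: the C4 alkyne sits on the fully substituted, oxygen-bearing C3, a hindered propargylic ester position. The enyne must then be reduced with E selectivity and defined regiochemistry by trans-hydrometalation and protodemetalation, whose fluoride or silver step meets the base-sensitive lactone and furanone.
- Comparison: the chosen route offers instead a diene whose two geometries are fixed in 16 and 53 and simply joined, with no redox chemistry on the macrocycle.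

Key step: step 6

Remark: chain intermediates 41–55 are named by target numbering; their centres C9, C14, C17, C19, C21, C23 and C25 have the target configuration (full assignment in the SMILES).

**Ring A fragment (steps 1–8)**

Step 1
Reactants: 1 (R)-4-(tert-butyldimethylsilyloxy)cyclopent-2-en-1-one
Product: 2 (R)-4-(tert-butyldimethylsilyloxy)-2-iodocyclopent-2-en-1-one
Conditions: I2, pyridine, CH2Cl2, 0 °C → rt
Reagents that add atoms: iodine, II
Why: α-Iodination of an enone by pyridine addition, iodination of the enolate and elimination; the C4 stereocentre is not touched.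

Step 2
Reactants: 2 (R)-4-(tert-butyldimethylsilyloxy)-2-iodocyclopent-2-en-1-one; 3 diethylzinc
Product: 4 (R)-4-(tert-butyldimethylsilyloxy)-2-ethylcyclopent-2-en-1-one
Conditions: Et2Zn, PdCl2(dppf) (5 mol %), THF, 0 °C → rt
Reagents that add atoms: diethylzinc (3), CC[Zn]CC
Why: Negishi coupling of an alkenyl iodide; the wide-bite-angle dppf ligand should make reductive elimination faster than β-hydride loss from the ethylpalladium intermediate.

Step 3
Reactants: 4 (R)-4-(tert-butyldimethylsilyloxy)-2-ethylcyclopent-2-en-1-one; 5 1-[(trimethylsilyl)ethynyl]-1,2-benziodoxol-3(1H)-one (TMS-EBX)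
Product: 7 (2R,4S)-4-(tert-butyldimethylsilyloxy)-2-ethyl-2-ethynylcyclopentan-1-one, via lithium cyclopentenolate 6 (not isolated)
Conditions: LiBH(sec-Bu)3, THF, −78 °C; then 5, Bu4NF, −78 → −40 °C
Reagents that add atoms: 1-[(trimethylsilyl)ethynyl]-1,2-benziodoxol-3(1H)-one (5), C[Si](C)(C)C#CI1OC(=O)c2ccccc12
Why: Conjugate hydride addition to the β-unsubstituted enone gives the regiodefined enolate 6, to which the silyloxy group is not β, and fluoride unmasks the ethynylbenziodoxolone, which transfers ethynyl to the enolate carbon (electrophilic alkynylation of a ketone enolate). The new quaternary centre C2 (C3 of the target) is set by attack on the ring face opposite the C4 silyloxy group.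

Step 4
Reactants: 7 (2R,4S)-4-(tert-butyldimethylsilyloxy)-2-ethyl-2-ethynylcyclopentan-1-one; 8 iodomethane
Product: 10 (2R,4S,5R)-4-(tert-butyldimethylsilyloxy)-2-ethyl-2-ethynyl-5-methylcyclopentan-1-one, via dilithio enolate acetylide 9 (not isolated)
Conditions: LiN(iPr)2 (2.2 equiv), THF, −78 °C; then MeI (1.1 equiv), −78 °C
Reagents that add atoms: iodomethane (8), CI
Why: C5 is the only enolisable position; the second equivalent of base is taken up by the alkyne C–H, and the lithium acetylide does not react with MeI at −78 °C. Enolate methylation occurs anti to the neighbouring silyloxy group, giving the 5R (trans) epimer, which step 5 corrects; the low temperature keeps the β-silyloxy enolate from eliminating.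

Step 5
Reactants: 10 (2R,4S,5R)-4-(tert-butyldimethylsilyloxy)-2-ethyl-2-ethynyl-5-methylcyclopentan-1-one
Product: 12 (2R,4S,5S)-4-(tert-butyldimethylsilyloxy)-2-ethyl-2-ethynyl-5-methylcyclopentan-1-one, via dilithio enolate acetylide 11 (not isolated)
Conditions: LiN(iPr)2 (2.3 equiv), THF, −78 → −50 °C; then AcOH, THF, −78 °C
Reagents that add atoms: none
Why: Kinetic protonation of the planar enolate: the proton comes from the face that carries only the slim ethynyl group, opposite the silyloxy and ethyl groups, so the methyl group ends up cis to the silyloxy group (5S).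

Step 6
Reactants: 12 (2R,4S,5S)-4-(tert-butyldimethylsilyloxy)-2-ethyl-2-ethynyl-5-methylcyclopentan-1-one
Product: 14 (3S,4S,6R)-4-(tert-butyldimethylsilyloxy)-6-ethyl-6-ethynyl-3-methyloxan-2-one, via Criegee adduct 13 (not isolated)
Conditions: urea–H2O2, (CF3CO)2O, Na2HPO4, CH2Cl2, 0 °C → rt
Reagents that add atoms: urea–hydrogen peroxide, NC(N)=O.OO (its oxygen is delivered as trifluoroperacetic acid, OOC(=O)C(F)(F)F)
Why: The peracid adds to the C1 carbonyl (C39 of the target) to give Criegee adduct 13, and the fully substituted C2 (C3 of the target), held anti-periplanar to the O–O bond, shifts from carbon to oxygen as trifluoroacetate leaves; the closest known reaction type is the Baeyer–Villiger oxidation of α-quaternary cyclopentanones. The six-membered lactone (C3, C36, C35, C37, C39, O41) is closed by ring expansion through this 1,2-shift and not by a cyclisation, so no exo or endo mode applies. No new stereocentre is formed: the shift goes with retention, so C3 keeps the configuration set in step 3 and C35 and C37 are untouched, the Na2HPO4 buffer guarding C37 against epimerisation. The step needs regioselectivity for migration of C3 over C37: C3 is tertiary and carries the developing positive charge better, whereas C37 is secondary and is deactivated inductively by the silyloxy group on C35. It also needs chemoselectivity for the ketone over the alkyne and the silyl ether: a terminal alkyne is a poor nucleophile towards peracids, and the buffer keeps the trifluoroacetic acid formed from cleaving the silyl ether. A strong peracid is chosen because the carbonyl lies between a quaternary and a tertiary carbon and adds weaker peracids slowly.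

Step 7
Reactants: 14 (3S,4S,6R)-4-(tert-butyldimethylsilyloxy)-6-ethyl-6-ethynyl-3-methyloxan-2-one
Product: 15 (3S,4S,6R)-6-ethyl-6-ethynyl-4-hydroxy-3-methyloxan-2-one
Conditions: aq. HF (48 %), MeCN, 0 °C → rt
Reagents that add atoms: none
Why: Acidic fluoride cleaves the secondary silyl ether without base, so the β-hydroxy lactone neither epimerises at C37 nor eliminates; it is done before tin is introduced.

Step 8
Reactants: 15 (3S,4S,6R)-6-ethyl-6-ethynyl-4-hydroxy-3-methyloxan-2-one
Product: 16 (3S,4S,6R)-6-ethyl-4-hydroxy-3-methyl-6-[(E)-2-(tributylstannyl)ethenyl]oxan-2-one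
Conditions: Bu3SnH, PdCl2(PPh3)2 (3 mol %), THF, 0 °C
Reagents that add atoms: tributyltin hydride, CCCC[SnH](CCCC)CCCC
Why: Palladium-catalysed syn hydrostannation of a terminal alkyne; the fully substituted propargylic carbon sends tin to the terminal carbon (C5), giving the (E)-alkenylstannane. Hydrostannation at 0 °C should outrun ionisation of the propargylic lactone C–O bond.

**Chain fragment C6–C32 (steps 9–33)**

Step 9
Reactants: 17 geraniol
Product: 18 [(2S,3S)-3-methyl-3-(4-methylpent-3-en-1-yl)oxiran-2-yl]methanol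
Conditions: Ti(OiPr)4 (5 mol %), L-(+)-diethyl tartrate (6 mol %), t-BuOOH, 4 Å MS, CH2Cl2, −20 °C
Reagents that add atoms: tert-butyl hydroperoxide, CC(C)(C)OO
Why: Sharpless asymmetric epoxidation; the L-(+)-tartrate complex delivers oxygen to the allylic alkene only and sets the tertiary centre that becomes C9.

Step 10
Reactants: 18 [(2S,3S)-3-methyl-3-(4-methylpent-3-en-1-yl)oxiran-2-yl]methanol
Product: 19 (2R,3S)-2-(chloromethyl)-3-methyl-3-(4-methylpent-3-en-1-yl)oxirane
Conditions: PPh3, CCl4, NaHCO3, reflux
Reagents that add atoms: tetrachloromethane, ClC(Cl)(Cl)Cl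
Why: Appel chlorination of the primary alcohol under buffered conditions leaves the epoxide intact; the descriptor at C2 changes only because chlorine changes the priorities.

Step 11
Reactants: 19 (2R,3S)-2-(chloromethyl)-3-methyl-3-(4-methylpent-3-en-1-yl)oxirane; 8 iodomethane
Product: 21 (S)-4,8-dimethylnon-7-en-2-yn-4-ol, via dilithium alkynide alkoxide 20 (not isolated)
Conditions: n-BuLi (3.2 equiv), THF, −40 °C; then MeI, −40 °C → rt
Reagents that add atoms: iodomethane (8), CI
Why: Base-induced double elimination of a 2,3-epoxy chloride: deprotonation of the chloromethyl group opens the epoxide to a chloroalkenyl alkoxide, loss of HCl gives the alkyne, and the third equivalent of base forms acetylide 20, which is methylated on carbon. The C–O bond of the tertiary carbinol is never broken, so the configuration from step 9 is kept.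

Step 12
Reactants: 21 (S)-4,8-dimethylnon-7-en-2-yn-4-ol
Product: 22 triethyl{[(4S)-4,8-dimethylnon-7-en-2-yn-4-yl]oxy}silane
Conditions: Et3SiOTf, 2,6-lutidine, CH2Cl2, −78 → 0 °C
Reagents that add atoms: triethylsilyl trifluoromethanesulfonate, CC[Si](CC)(CC)OS(=O)(=O)C(F)(F)F
Why: The silyl triflate silylates the hindered tertiary alcohol; protection is needed because a free C9 hydroxyl would form a lactol with the C14 aldehyde made in step 14.

Step 13
Reactants: 22 triethyl{[(4S)-4,8-dimethylnon-7-en-2-yn-4-yl]oxy}silane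
Product: 24 triethyl{[(2E,4S)-2-iodo-4,8-dimethylnona-2,7-dien-4-yl]oxy}silane, via alkenylzirconocene chloride 23 (not isolated)
Conditions: Cp2Zr(H)Cl, THF, rt → 45 °C; then I2, 0 °C
Reagents that add atoms: iodine, II
Why: Syn hydrozirconation puts zirconium on the methyl-bearing alkyne carbon, away from the fully substituted silyloxy carbon, and iodinolysis with retention gives the (E)-iodoalkene with iodine trans to C9. The trisubstituted alkene is hydrozirconated far more slowly than the alkyne.

Step 14
Reactants: 24 triethyl{[(2E,4S)-2-iodo-4,8-dimethylnona-2,7-dien-4-yl]oxy}silane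
Product: 25 (4S,5E)-6-iodo-4-methyl-4-(triethylsilyloxy)hept-5-enal
Conditions: OsO4 (2 mol %), NaIO4, 2,6-lutidine, dioxane/H2O, rt
Reagents that add atoms: sodium periodate, [Na+].[O-]I(=O)(=O)=O (oxygen relayed by osmium tetroxide, O=[Os](=O)(=O)=O)
Why: Johnson–Lemieux cleavage; OsO4 picks the electron-rich trisubstituted alkene over the hindered, electron-poor iodoalkene.

Step 15
Reactants: 26 ethyl (S)-lactate
Product: 27 (S)-2-hydroxy-N-methoxy-N-methylpropanamide
Conditions: MeNH(OMe)·HCl, iPrMgCl, THF, −20 → 0 °C
Reagents that add atoms: N,O-dimethylhydroxylamine hydrochloride, CNOC.Cl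
Why: Aminolysis of the ester by the magnesium amide gives the Weinreb amide without racemisation of the α-alkoxide centre.

Step 16
Reactants: 27 (S)-2-hydroxy-N-methoxy-N-methylpropanamide; 28 ethylmagnesium bromide
Product: 29 (S)-2-hydroxypentan-3-one
Conditions: EtMgBr, THF, 0 °C → rt
Reagents that add atoms: ethylmagnesium bromide (28), CC[Mg]Br
Why: Weinreb ketone synthesis; the chelated tetrahedral intermediate stops the addition at the ketone stage.

Step 17
Reactants: 29 (S)-2-hydroxypentan-3-one
Product: 30 (S)-3-oxopentan-2-yl benzoate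
Conditions: (PhCO)2O, DMAP, iPr2NEt, CH2Cl2, rt
Reagents that add atoms: benzoic anhydride, O=C(OC(=O)c1ccccc1)c1ccccc1
Why: DMAP-catalysed acylation of the secondary alcohol gives the lactate-derived ketone used as chiral propionate equivalent.

Step 18
Reactants: 30 (S)-3-oxopentan-2-yl benzoate; 25 (4S,5E)-6-iodo-4-methyl-4-(triethylsilyloxy)hept-5-enal
Product: 32 (2S,4R,5R,8S,9E)-5-hydroxy-10-iodo-4,8-dimethyl-3-oxo-8-(triethylsilyloxy)undec-9-en-2-yl benzoate, via boron enolate 31 (not isolated)
Conditions: c-Hex2BCl, Me2NEt, Et2O, −78 → 0 °C; then 25, −78 → −25 °C; then MeOH, pH 7 buffer, H2O2, 0 °C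
Reagents that add atoms: none
Why: Boron-mediated anti aldol of a lactate-derived ketone (Paterson aldol): the (E)-enolate 31 reacts through a chair transition state to give the 14,17-anti relationship. The benzoyloxy stereocentre (hydrogen eclipsing the enolate, benzoate on the aldehyde side) fixes the absolute sense at C14 and C17; the remote C9 centre has no influence.

Step 19
Reactants: 32 (2S,4R,5R,8S,9E)-5-hydroxy-10-iodo-4,8-dimethyl-3-oxo-8-(triethylsilyloxy)undec-9-en-2-yl benzoate; 33 trimethyloxonium tetrafluoroborate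
Product: 34 (2S,4R,5R,8S,9E)-10-iodo-5-methoxy-4,8-dimethyl-3-oxo-8-(triethylsilyloxy)undec-9-en-2-yl benzoate
Conditions: Me3OBF4, 1,8-bis(dimethylamino)naphthalene, CH2Cl2, rt
Reagents that add atoms: trimethyloxonium tetrafluoroborate (33), C[O+](C)C.F[B-](F)(F)F
Why: O-Methylation with an oxonium salt and a non-nucleophilic base avoids the retro-aldol and β-elimination that alkoxide conditions would cause in a β-hydroxy ketone.

Step 20
Reactants: 34 (2S,4R,5R,8S,9E)-10-iodo-5-methoxy-4,8-dimethyl-3-oxo-8-(triethylsilyloxy)undec-9-en-2-yl benzoate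
Product: 35 (4R,5R,8S,9E)-10-iodo-5-methoxy-4,8-dimethyl-8-(triethylsilyloxy)undec-9-en-3-one
Conditions: SmI2, THF/MeOH, −78 °C
Reagents that add atoms: none
Why: Samarium diiodide reduces the α-acyloxy ketone by two single-electron transfers with loss of benzoate, and MeOH protonates the samarium enolate to the ethyl ketone. The enolate forms away from the methoxy group, and the iodoalkene is not reduced at −78 °C without a polar additive.

Step 21
Reactants: 36 1,2:5,6-di-O-isopropylidene-D-mannitol
Product: 37 (R)-2,2-dimethyl-1,3-dioxolane-4-carbaldehyde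
Conditions: NaIO4, aq. NaHCO3, CH2Cl2, rt
Reagents that add atoms: none
Why: Periodate glycol cleavage of the central diol gives two molecules of the aldehyde, which is used at once; its stereocentre becomes C25.

Step 22
Reactants: 35 (4R,5R,8S,9E)-10-iodo-5-methoxy-4,8-dimethyl-8-(triethylsilyloxy)undec-9-en-3-one; 37 (R)-2,2-dimethyl-1,3-dioxolane-4-carbaldehyde
Product: 39 (1S,2R,4R,5R,8S,9E)-1-[(4R)-2,2-dimethyl-1,3-dioxolan-4-yl]-1-hydroxy-10-iodo-5-methoxy-2,4,8-trimethyl-8-(triethylsilyloxy)undec-9-en-3-one, via boron enolate 38 (not isolated)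
Conditions: c-Hex2BCl, Et3N, Et2O, −78 → 0 °C; then 37, −78 → −20 °C; then MeOH, pH 7 buffer, H2O2, 0 °C
Reagents that add atoms: none
Why: Second boron-mediated anti aldol: enolisation occurs on the ethyl side, the (E)-enolate 38 gives 21,23-anti, and the C17 centre with its β-methoxy group directs attack so that the C17 and C21 methyl groups are anti. The α-alkoxy aldehyde reacts in its Felkin–Anh (Cornforth) sense, placing O24 anti to O26, so all three elements are matched.

Step 23
Reactants: 39 (1S,2R,4R,5R,8S,9E)-1-[(4R)-2,2-dimethyl-1,3-dioxolan-4-yl]-1-hydroxy-10-iodo-5-methoxy-2,4,8-trimethyl-8-(triethylsilyloxy)undec-9-en-3-one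
Product: 40 (1S,2S,3S,4S,5R,8S,9E)-1-[(4R)-2,2-dimethyl-1,3-dioxolan-4-yl]-10-iodo-5-methoxy-2,4,8-trimethyl-8-(triethylsilyloxy)undec-9-ene-1,3-diol
Conditions: Me4NBH(OAc)3, MeCN/AcOH, −30 °C
Reagents that add atoms: none
Why: Evans–Saksena reduction: the C23 hydroxyl binds the acetoxyborohydride and delivers hydride intramolecularly through a chair transition state, giving the 19,23-anti diol and with it the C19 configuration.

Step 24
Reactants: 40 (1S,2S,3S,4S,5R,8S,9E)-1-[(4R)-2,2-dimethyl-1,3-dioxolan-4-yl]-10-iodo-5-methoxy-2,4,8-trimethyl-8-(triethylsilyloxy)undec-9-ene-1,3-diol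
Product: 41 silylene acetonide of the C6–C29 chain (6-iodo; 9-OSiEt3; 14-OMe; 19,23-O-Si(t-Bu)2; 25,29-O-isopropylidene)
Conditions: t-Bu2Si(OTf)2, 2,6-lutidine, CH2Cl2, 0 °C
Reagents that add atoms: di-tert-butylsilyl bis(trifluoromethanesulfonate), CC(C)(C)[Si](OS(=O)(=O)C(F)(F)F)(OS(=O)(=O)C(F)(F)F)C(C)(C)C
Why: The 1,3-diol is tied up as a six-membered silylene, which resists mild acid and oxidants and falls to HF·pyridine at the end.

Step 25
Reactants: 41 silylene acetonide of the C6–C29 chain
Product: 42 25,29-diol of the C6–C29 chain (19,23-silylene and 9-OSiEt3 kept)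
Conditions: PPTS, MeOH, 35 °C
Reagents that add atoms: none
Why: Acid-catalysed transacetalisation cleaves the terminal dioxolane much faster than the hindered silylene or the tertiary silyl ether. Any C9 silyl ether lost here is restored in step 26.

Step 26
Reactants: 42 25,29-diol of the C6–C29 chain
Product: 43 25,29-bis(triethylsilyl) ether of the C6–C29 chain
Conditions: Et3SiOTf, 2,6-lutidine, CH2Cl2, −78 → 0 °C
Reagents that add atoms: triethylsilyl trifluoromethanesulfonate, CC[Si](CC)(CC)OS(=O)(=O)C(F)(F)F
Why: Exhaustive silylation with the triflate covers both hydroxyls, and a tertiary C9 hydroxyl if one was set free, so a single compound results.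

Step 27
Reactants: 43 25,29-bis(triethylsilyl) ether of the C6–C29 chain
Product: 44 C29 aldehyde of the C6–C29 chain (25-OSiEt3; 19,23-silylene; 9-OSiEt3)
Conditions: (COCl)2, DMSO, CH2Cl2, −78 → −30 °C; then Et3N, −78 → 0 °C
Reagents that add atoms: none
Why: Under Swern conditions a primary triethylsilyl ether is cleaved by the activated sulfoxide and oxidised to the aldehyde, while secondary and tertiary silyl ethers stay (selective oxidative deprotection of primary silyl ethers).

Step 28
Reactants: 45 but-3-yn-1-ol
Product: 46 1-[(but-3-yn-1-yloxy)methyl]-4-methoxybenzene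
Conditions: NaH, 4-methoxybenzyl chloride, Bu4NI (cat.), THF/DMF, 0 °C → rt
Reagents that add atoms: 4-methoxybenzyl chloride, COc1ccc(CCl)cc1
Why: Williamson etherification; one equivalent of NaH deprotonates only the hydroxyl, not the alkyne C–H.

Step 29
Reactants: 44 C29 aldehyde of the C6–C29 chain; 46 1-[(but-3-yn-1-yloxy)methyl]-4-methoxybenzene
Product: 48 C29 propargylic alcohol of the C6–C32 chain (both C29 epimers; 32-O-PMB; 25-OSiEt3), via lithium acetylide 47 (not isolated)
Conditions: 46, n-BuLi, THF, −78 °C; then 44, −78 °C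
Reagents that add atoms: none
Why: Addition of a lithium acetylide to the α-silyloxy aldehyde forms C28–C29; the C29 configuration does not matter because it is oxidised in step 30, and the low temperature prevents silyl migration and epimerisation at C25.

Step 30
Reactants: 48 C29 propargylic alcohol of the C6–C32 chain
Product: 49 C29 ynone of the C6–C32 chain (C27≡C28; 32-O-PMB; 25-OSiEt3)
Conditions: Dess–Martin periodinane, NaHCO3, CH2Cl2, 0 °C → rt
Reagents that add atoms: none
Why: Buffered periodinane oxidation of the propargylic alcohol is neutral and leaves the silyl ethers, the iodoalkene and C25 alone.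

Step 31
Reactants: 49 C29 ynone of the C6–C32 chain
Product: 51 3(2H)-furanone of the C6–C32 chain (32-O-PMB; 19,23-silylene; 9-OSiEt3), via 25-hydroxy ynone 50 (not isolated)
Conditions: PPTS, MeOH/CH2Cl2, 0 °C → rt; solvent exchange; (Ph3P)AuNTf2 (5 mol %), toluene, rt
Reagents that add atoms: none
Why: Mild acid removes the secondary silyl ether next to the ketone, and the gold catalyst activates the ynone for 5-endo-dig attack of the C25 hydroxyl on C27 (cycloisomerisation of α′-hydroxy ynones to 3(2H)-furanones). No bond to C25 is broken, so its configuration from 37 is kept, and the neutral medium protects the now acidic C25–H.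

Step 32
Reactants: 51 3(2H)-furanone of the C6–C32 chain (32-O-PMB)
Product: 52 furanone primary alcohol of the C6–C32 chain (C32 hydroxyl)
Conditions: DDQ, CH2Cl2/pH 7 buffer, 0 °C
Reagents that add atoms: none
Why: Oxidative removal of the 4-methoxybenzyl ether under buffered, neutral conditions; the diene is not yet present, and the vinylogous ester and the iodoalkene are too electron-poor to react.

Step 33
Reactants: 52 furanone primary alcohol of the C6–C32 chain
Product: 53 furanone acetic acid of the C6–C32 chain (6-iodo; 9-OSiEt3; 19,23-silylene)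
Conditions: TEMPO (cat.), PhI(OAc)2, MeCN/H2O, rt
Reagents that add atoms: water, O
Why: The oxoammonium salt oxidises the primary alcohol to the aldehyde and, through its hydrate, to the acid at near-neutral pH, which spares C25 and the silyl groups.

**Union and ring closure (steps 34–36)**

Step 34
Reactants: 53 furanone acetic acid of the C6–C32 chain; 16 (3S,4S,6R)-6-ethyl-4-hydroxy-3-methyl-6-[(E)-2-(tributylstannyl)ethenyl]oxan-2-one
Product: 54 seco ester (O34–C32 ester; C5 stannane; C6 iodide; 9-OSiEt3; 19,23-silylene)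
Conditions: EDC·HCl, DMAP (cat.), CH2Cl2, 0 °C → rt
Reagents that add atoms: none
Why: Carbodiimide esterification of the only free hydroxyl; stannane, iodoalkene and silyl groups are inert, and low temperature with little DMAP limits enolisation at C25 and elimination at C37.

Step 35
Reactants: 54 seco ester
Product: 55 protected macrocycle (9-OSiEt3; 19,23-O-Si(t-Bu)2)
Conditions: Pd(PPh3)4 (20 mol %), Cu(O2CC4H3S) (copper thiophene-2-carboxylate), [NBu4][Ph2PO2], DMF, rt, 1 mM
Reagents that add atoms: none
Why: Intramolecular Stille coupling, with the copper carboxylate speeding transmetalation and the phosphinate binding tin, runs at room temperature without base. Both alkene geometries are retained, so the (4E,6E)-diene and the 21-membered ring form together; high dilution suppresses oligomers.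

Step 36
Reactants: 55 protected macrocycle
Product: 56 CNP0226414.1 (target)
Conditions: HF·pyridine, pyridine, THF, 0 °C → rt
Reagents that add atoms: none
Why: Buffered HF·pyridine cleaves the silylene and the tertiary triethylsilyl ether without base, sparing C25, the β-acyloxy lactone and the tertiary dienylic C–O bonds.

**Compound list**

1 | (R)-4-(tert-butyldimethylsilyloxy)cyclopent-2-en-1-one | O=C1C=C[C@H](O[Si](C)(C)C(C)(C)C)C1 | starting material
2 | (R)-4-(tert-butyldimethylsilyloxy)-2-iodocyclopent-2-en-1-one | O=C1C(I)=C[C@H](O[Si](C)(C)C(C)(C)C)C1 | intermediate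
3 | diethylzinc | CC[Zn]CC | starting material
4 | (R)-4-(tert-butyldimethylsilyloxy)-2-ethylcyclopent-2-en-1-one | CCC1=C[C@H](O[Si](C)(C)C(C)(C)C)CC1=O | intermediate
5 | 1-[(trimethylsilyl)ethynyl]-1,2-benziodoxol-3(1H)-one (TMS-EBX) | C[Si](C)(C)C#CI1OC(=O)c2ccccc12 | starting material
6 | lithium (S)-4-(tert-butyldimethylsilyloxy)-2-ethylcyclopent-1-en-1-olate | CCC1=C([O-])C[C@@H](O[Si](C)(C)C(C)(C)C)C1.[Li+] | intermediate
7 | (2R,4S)-4-(tert-butyldimethylsilyloxy)-2-ethyl-2-ethynylcyclopentan-1-one | CC[C@]1(C#C)C[C@H](O[Si](C)(C)C(C)(C)C)CC1=O | intermediate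
8 | iodomethane | CI | starting material
9 | dilithio C5 enolate/acetylide of 7 | CC[C@]1(C#[C-])C[C@H](O[Si](C)(C)C(C)(C)C)C=C1[O-].[Li+].[Li+] | intermediate
10 | (2R,4S,5R)-4-(tert-butyldimethylsilyloxy)-2-ethyl-2-ethynyl-5-methylcyclopentan-1-one | CC[C@]1(C#C)C[C@H](O[Si](C)(C)C(C)(C)C)[C@@H](C)C1=O | intermediate
11 | dilithio C5 enolate/acetylide of 10 | CC[C@]1(C#[C-])C[C@H](O[Si](C)(C)C(C)(C)C)C(C)=C1[O-].[Li+].[Li+] | intermediate
12 | (2R,4S,5S)-4-(tert-butyldimethylsilyloxy)-2-ethyl-2-ethynyl-5-methylcyclopentan-1-one | CC[C@]1(C#C)C[C@H](O[Si](C)(C)C(C)(C)C)[C@H](C)C1=O | intermediate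
13 | Criegee adduct of 12 (1-hydroxy-1-trifluoroacetylperoxy; C1 configuration undefined) | CC[C@]1(C#C)C[C@H](O[Si](C)(C)C(C)(C)C)[C@H](C)C1(O)OOC(=O)C(F)(F)F | intermediate
14 | (3S,4S,6R)-4-(tert-butyldimethylsilyloxy)-6-ethyl-6-ethynyl-3-methyloxan-2-one | CC[C@]1(C#C)C[C@H](O[Si](C)(C)C(C)(C)C)[C@H](C)C(=O)O1 | intermediate
15 | (3S,4S,6R)-6-ethyl-6-ethynyl-4-hydroxy-3-methyloxan-2-one | CC[C@]1(C#C)C[C@H](O)[C@H](C)C(=O)O1 | intermediate
16 | (3S,4S,6R)-6-ethyl-4-hydroxy-3-methyl-6-[(E)-2-(tributylstannyl)ethenyl]oxan-2-one | CC[C@]1(/C=C/[Sn](CCCC)(CCCC)CCCC)C[C@H](O)[C@H](C)C(=O)O1 | intermediate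
17 | geraniol, (2E)-3,7-dimethylocta-2,6-dien-1-ol | CC(C)=CCC/C(C)=C/CO | starting material
18 | [(2S,3S)-3-methyl-3-(4-methylpent-3-en-1-yl)oxiran-2-yl]methanol | OC[C@@H]1O[C@@]1(C)CCC=C(C)C | intermediate
19 | (2R,3S)-2-(chloromethyl)-3-methyl-3-(4-methylpent-3-en-1-yl)oxirane | ClC[C@@H]1O[C@@]1(C)CCC=C(C)C | intermediate
20 | dilithium (S)-3,7-dimethyloct-6-en-1-yn-1-id-3-olate | [Li+].[Li+].[C-]#C[C@@](C)([O-])CCC=C(C)C | intermediate
21 | (S)-4,8-dimethylnon-7-en-2-yn-4-ol | CC#C[C@@](C)(O)CCC=C(C)C | intermediate
22 | triethyl{[(4S)-4,8-dimethylnon-7-en-2-yn-4-yl]oxy}silane | CC#C[C@@](C)(O[Si](CC)(CC)CC)CCC=C(C)C | intermediate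
23 | chlorobis(cyclopentadienyl)[(2E,4S)-4,8-dimethyl-4-(triethylsilyloxy)nona-2,7-dien-2-yl]zirconium | C/C(=C\[C@@](C)(O[Si](CC)(CC)CC)CCC=C(C)C)[Zr](Cl)(C1C=CC=C1)C1C=CC=C1 | intermediate
24 | triethyl{[(2E,4S)-2-iodo-4,8-dimethylnona-2,7-dien-4-yl]oxy}silane | C/C(I)=C\[C@@](C)(O[Si](CC)(CC)CC)CCC=C(C)C | intermediate
25 | (4S,5E)-6-iodo-4-methyl-4-(triethylsilyloxy)hept-5-enal | C/C(I)=C\[C@@](C)(O[Si](CC)(CC)CC)CCC=O | intermediate
26 | ethyl (S)-lactate | CCOC(=O)[C@H](C)O | starting material
27 | (S)-2-hydroxy-N-methoxy-N-methylpropanamide | CON(C)C(=O)[C@H](C)O | intermediate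
28 | ethylmagnesium bromide | CC[Mg]Br | starting material
29 | (S)-2-hydroxypentan-3-one | CCC(=O)[C@H](C)O | intermediate
30 | (S)-3-oxopentan-2-yl benzoate | CCC(=O)[C@H](C)OC(=O)c1ccccc1 | intermediate
31 | (E)-dicyclohexylboron enolate of 30 | C/C=C(/OB(C1CCCCC1)C1CCCCC1)[C@H](C)OC(=O)c1ccccc1 | intermediate
32 | (2S,4R,5R,8S,9E)-5-hydroxy-10-iodo-4,8-dimethyl-3-oxo-8-(triethylsilyloxy)undec-9-en-2-yl benzoate | C/C(I)=C\[C@@](C)(O[Si](CC)(CC)CC)CC[C@@H](O)[C@@H](C)C(=O)[C@H](C)OC(=O)c1ccccc1 | intermediate
33 | trimethyloxonium tetrafluoroborate | C[O+](C)C.F[B-](F)(F)F | starting material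
34 | (2S,4R,5R,8S,9E)-10-iodo-5-methoxy-4,8-dimethyl-3-oxo-8-(triethylsilyloxy)undec-9-en-2-yl benzoate | C/C(I)=C\[C@@](C)(O[Si](CC)(CC)CC)CC[C@@H](OC)[C@@H](C)C(=O)[C@H](C)OC(=O)c1ccccc1 | intermediate
35 | (4R,5R,8S,9E)-10-iodo-5-methoxy-4,8-dimethyl-8-(triethylsilyloxy)undec-9-en-3-one | C/C(I)=C\[C@@](C)(O[Si](CC)(CC)CC)CC[C@@H](OC)[C@@H](C)C(=O)CC | intermediate
36 | 1,2:5,6-di-O-isopropylidene-D-mannitol | CC1(C)OC[C@@H](O1)[C@@H](O)[C@H](O)[C@H]1COC(C)(C)O1 | starting material
37 | (R)-2,2-dimethyl-1,3-dioxolane-4-carbaldehyde | O=C[C@H]1COC(C)(C)O1 | intermediate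
38 | (E)-dicyclohexylboron enolate of 35 | C/C(I)=C\[C@@](C)(O[Si](CC)(CC)CC)CC[C@@H](OC)[C@@H](C)/C(OB(C1CCCCC1)C1CCCCC1)=C\C | intermediate
39 | (1S,2R,4R,5R,8S,9E)-1-[(4R)-2,2-dimethyl-1,3-dioxolan-4-yl]-1-hydroxy-10-iodo-5-methoxy-2,4,8-trimethyl-8-(triethylsilyloxy)undec-9-en-3-one | C/C(I)=C\[C@@](C)(O[Si](CC)(CC)CC)CC[C@@H](OC)[C@@H](C)C(=O)[C@H](C)[C@H](O)[C@H]1COC(C)(C)O1 | intermediate
40 | (1S,2S,3S,4S,5R,8S,9E)-1-[(4R)-2,2-dimethyl-1,3-dioxolan-4-yl]-10-iodo-5-methoxy-2,4,8-trimethyl-8-(triethylsilyloxy)undec-9-ene-1,3-diol | C/C(I)=C\[C@@](C)(O[Si](CC)(CC)CC)CC[C@@H](OC)[C@@H](C)[C@@H](O)[C@H](C)[C@H](O)[C@H]1COC(C)(C)O1 | intermediate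
41 | silylene acetonide of the C6–C29 chain (6-iodo; 9-OSiEt3; 14-OMe; 19,23-O-Si(t-Bu)2; 25,29-O-isopropylidene) | C/C(I)=C\[C@@](C)(O[Si](CC)(CC)CC)CC[C@@H](OC)[C@@H](C)[C@H]1O[Si](C(C)(C)C)(C(C)(C)C)O[C@@H]([C@H]1C)[C@H]2COC(C)(C)O2 | intermediate
42 | 25,29-diol of the C6–C29 chain (silylene and 9-OSiEt3 kept) | C/C(I)=C\[C@@](C)(O[Si](CC)(CC)CC)CC[C@@H](OC)[C@@H](C)[C@H]1O[Si](C(C)(C)C)(C(C)(C)C)O[C@@H]([C@H]1C)[C@H](O)CO | intermediate
43 | 25,29-bis(triethylsilyl) ether of the C6–C29 chain | C/C(I)=C\[C@@](C)(O[Si](CC)(CC)CC)CC[C@@H](OC)[C@@H](C)[C@H]1O[Si](C(C)(C)C)(C(C)(C)C)O[C@@H]([C@H]1C)[C@H](O[Si](CC)(CC)CC)CO[Si](CC)(CC)CC | intermediate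
44 | C29 aldehyde of the C6–C29 chain (25-OSiEt3) | C/C(I)=C\[C@@](C)(O[Si](CC)(CC)CC)CC[C@@H](OC)[C@@H](C)[C@H]1O[Si](C(C)(C)C)(C(C)(C)C)O[C@@H]([C@H]1C)[C@H](O[Si](CC)(CC)CC)C=O | intermediate
45 | but-3-yn-1-ol | C#CCCO | starting material
46 | 1-[(but-3-yn-1-yloxy)methyl]-4-methoxybenzene | C#CCCOCc1ccc(OC)cc1 | intermediate
47 | lithium acetylide of 46 | [Li+].[C-]#CCCOCc1ccc(OC)cc1 | intermediate
48 | C29 propargylic alcohol of the C6–C32 chain (both C29 epimers; 32-O-PMB; 25-OSiEt3) | C/C(I)=C\[C@@](C)(O[Si](CC)(CC)CC)CC[C@@H](OC)[C@@H](C)[C@H]1O[Si](C(C)(C)C)(C(C)(C)C)O[C@@H]([C@H]1C)[C@H](O[Si](CC)(CC)CC)C(O)C#CCCOCc2ccc(OC)cc2 | intermediate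
49 | C29 ynone of the C6–C32 chain (32-O-PMB; 25-OSiEt3) | C/C(I)=C\[C@@](C)(O[Si](CC)(CC)CC)CC[C@@H](OC)[C@@H](C)[C@H]1O[Si](C(C)(C)C)(C(C)(C)C)O[C@@H]([C@H]1C)[C@H](O[Si](CC)(CC)CC)C(=O)C#CCCOCc2ccc(OC)cc2 | intermediate
50 | 25-hydroxy ynone of the C6–C32 chain | C/C(I)=C\[C@@](C)(O[Si](CC)(CC)CC)CC[C@@H](OC)[C@@H](C)[C@H]1O[Si](C(C)(C)C)(C(C)(C)C)O[C@@H]([C@H]1C)[C@H](O)C(=O)C#CCCOCc2ccc(OC)cc2 | intermediate
51 | 3(2H)-furanone of the C6–C32 chain (32-O-PMB) | C/C(I)=C\[C@@](C)(O[Si](CC)(CC)CC)CC[C@@H](OC)[C@@H](C)[C@H]1O[Si](C(C)(C)C)(C(C)(C)C)O[C@@H]([C@H]1C)[C@@H]2OC(=CC2=O)CCOCc3ccc(OC)cc3 | intermediate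
52 | furanone primary alcohol of the C6–C32 chain | C/C(I)=C\[C@@](C)(O[Si](CC)(CC)CC)CC[C@@H](OC)[C@@H](C)[C@H]1O[Si](C(C)(C)C)(C(C)(C)C)O[C@@H]([C@H]1C)[C@@H]2OC(=CC2=O)CCO | intermediate
53 | furanone acetic acid of the C6–C32 chain | C/C(I)=C\[C@@](C)(O[Si](CC)(CC)CC)CC[C@@H](OC)[C@@H](C)[C@H]1O[Si](C(C)(C)C)(C(C)(C)C)O[C@@H]([C@H]1C)[C@@H]2OC(=CC2=O)CC(=O)O | intermediate
54 | seco ester of 53 and 16 | C/C(I)=C\[C@@](C)(O[Si](CC)(CC)CC)CC[C@@H](OC)[C@@H](C)[C@H]1O[Si](C(C)(C)C)(C(C)(C)C)O[C@@H]([C@H]1C)[C@@H]2OC(=CC2=O)CC(=O)O[C@H]3C[C@](CC)(/C=C/[Sn](CCCC)(CCCC)CCCC)OC(=O)[C@H]3C | intermediate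
55 | protected macrocycle (9-OSiEt3; 19,23-O-Si(t-Bu)2) | CC[C@]12/C=C/C(C)=C/[C@@](C)(O[Si](CC)(CC)CC)CC[C@@H](OC)[C@@H](C)[C@H]4O[Si](C(C)(C)C)(C(C)(C)C)O[C@@H]([C@H]4C)[C@@H]3OC(=CC3=O)CC(=O)O[C@@H](C1)[C@H](C)C(=O)O2 | intermediate
56 | CNP0226414.1 | CC[C@]12/C=C/C(C)=C/[C@@](C)(O)CC[C@@H](OC)[C@@H](C)[C@@H](O)[C@H](C)[C@H](O)[C@@H]3OC(=CC3=O)CC(=O)O[C@@H](C1)[C@H](C)C(=O)O2 | target

**Step count and risk**

Total: 36 steps. Longest linear sequence: 23 steps (17 to 56 through steps 9–14, 18–20, 22–27, 29–36); the ring A branch is 8 steps to 16.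

Step 6 (key step). Oxygen may be inserted on the wrong side (migration of C37 instead of C3) if the ethynyl group lowers the migratory aptitude of C3 more than expected. Slow addition to the hindered carbonyl may also leave time for alkyne oxidation or silyl ether cleavage. Fallback, from 7 back to 14: the oxygen is inserted before C38 is introduced, so that the competing carbon is a CH2 group of much lower migratory aptitude. Buffered CF3CO3H on 7 gives (4S,6R)-4-(tert-butyldimethylsilyloxy)-6-ethyl-6-ethynyloxan-2-one F1. The lactone enolate (LiN(iPr)2, 2.2 equiv, −78 °C) is methylated anti to the silyloxy group to (3R,4S,6R)-4-(tert-butyldimethylsilyloxy)-6-ethyl-6-ethynyl-3-methyloxan-2-one F2. A second enolisation with kinetic protonation (AcOH, −78 °C) then gives 14.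

Step 3. Hydride may add 1,2 instead of 1,4, the enolate may exchange protons with product before it is alkynylated, and a silyloxy group two atoms away may discriminate the faces poorly. Fallback, from 4 back to 16: the ethynyl group is replaced by a benzyloxymethyl group during the ring chemistry.
- Enolate 6 is trapped with benzyl chloromethyl ether (plain SN2 alkylation anti to the silyloxy group) to give (2R,4S)-2-[(benzyloxy)methyl]-4-(tert-butyldimethylsilyloxy)-2-ethylcyclopentan-1-one F3.
- Methylation as in step 4 gives the (2R,4S,5R)-5-methyl derivative of this ketone F4, and kinetic protonation as in step 5 gives its (2R,4S,5S)-epimer F5.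
- Buffered CF3CO3H gives (3S,4S,6R)-6-[(benzyloxy)methyl]-4-(tert-butyldimethylsilyloxy)-6-ethyl-3-methyloxan-2-one F6.
- Hydrogenolysis (H2, Pd/C, EtOAc) gives (3S,4S,6R)-4-(tert-butyldimethylsilyloxy)-6-ethyl-6-(hydroxymethyl)-3-methyloxan-2-one F7, and Dess–Martin oxidation gives the 6-formyl analogue of 14 F8.
- Takai–Hodgson olefination (CrCl2, Bu3SnCHBr2, LiI, THF/DMF) gives (3S,4S,6R)-4-(tert-butyldimethylsilyloxy)-6-ethyl-3-methyl-6-[(E)-2-(tributylstannyl)ethenyl]oxan-2-one F9, and HF·pyridine buffered with pyridine gives 16.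

Step 5. The C5 enolate may expel silyloxide (E1cB) if it warms, deprotonation of the hindered C5–H may be incomplete, and protonation may not be fully face-selective. Fallback, from 4 back to 12: the C5 chemistry is moved to the enone, whose cross-conjugated dienolate cannot lose silyloxide without forming an antiaromatic dienone. Deprotonation of 4 (LiN(iPr)2, −78 °C) and MeI give (4S,5R)-4-(tert-butyldimethylsilyloxy)-2-ethyl-5-methylcyclopent-2-en-1-one F10. A second deprotonation and AcOH quench at −78 °C give the (4S,5S)-epimer F11. The reductive alkynylation of step 3 applied to F11, now anti to both the silyloxy and the methyl group, gives 12 directly.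

Step 35. Zerovalent palladium may ionise the tertiary allylic lactone bond C3–O41 once the diene has formed. Oligomerisation may compete with closure of the 21-membered ring, the stannane may be protonated off, and C25 may epimerise in DMF in the presence of carboxylate. Fallback, from 16 and 53 back to 55: the fragments are first joined at C5–C6 by an intermolecular Stille coupling under the same conditions without dilution, giving the seco hydroxy acid F12. The ring is then closed at O34–C32 by Shiina macrolactonisation (2-methyl-6-nitrobenzoic anhydride, DMAP, CH2Cl2, high dilution), giving 55.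

Further compounds

F1 | step 6 | (4S,6R)-4-(tert-butyldimethylsilyloxy)-6-ethyl-6-ethynyloxan-2-one | CC[C@]1(C#C)C[C@H](O[Si](C)(C)C(C)(C)C)CC(=O)O1
F2 | step 6 | (3R,4S,6R)-4-(tert-butyldimethylsilyloxy)-6-ethyl-6-ethynyl-3-methyloxan-2-one | CC[C@]1(C#C)C[C@H](O[Si](C)(C)C(C)(C)C)[C@@H](C)C(=O)O1
F3 | step 3 | (2R,4S)-2-[(benzyloxy)methyl]-4-(tert-butyldimethylsilyloxy)-2-ethylcyclopentan-1-one | CC[C@]1(COCc2ccccc2)C[C@H](O[Si](C)(C)C(C)(C)C)CC1=O
F4 | step 3 | (2R,4S,5R)-2-[(benzyloxy)methyl]-4-(tert-butyldimethylsilyloxy)-2-ethyl-5-methylcyclopentan-1-one | CC[C@]1(COCc2ccccc2)C[C@H](O[Si](C)(C)C(C)(C)C)[C@@H](C)C1=O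
F5 | step 3 | (2R,4S,5S)-2-[(benzyloxy)methyl]-4-(tert-butyldimethylsilyloxy)-2-ethyl-5-methylcyclopentan-1-one | CC[C@]1(COCc2ccccc2)C[C@H](O[Si](C)(C)C(C)(C)C)[C@H](C)C1=O
F6 | step 3 | (3S,4S,6R)-6-[(benzyloxy)methyl]-4-(tert-butyldimethylsilyloxy)-6-ethyl-3-methyloxan-2-one | CC[C@]1(COCc2ccccc2)C[C@H](O[Si](C)(C)C(C)(C)C)[C@H](C)C(=O)O1
F7 | step 3 | (3S,4S,6R)-4-(tert-butyldimethylsilyloxy)-6-ethyl-6-(hydroxymethyl)-3-methyloxan-2-one | CC[C@]1(CO)C[C@H](O[Si](C)(C)C(C)(C)C)[C@H](C)C(=O)O1
F8 | step 3 | 6-formyl analogue of 14 (aldehyde in place of the ethynyl group) | CC[C@]1(C=O)C[C@H](O[Si](C)(C)C(C)(C)C)[C@H](C)C(=O)O1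
F9 | step 3 | (3S,4S,6R)-4-(tert-butyldimethylsilyloxy)-6-ethyl-3-methyl-6-[(E)-2-(tributylstannyl)ethenyl]oxan-2-one | CC[C@]1(/C=C/[Sn](CCCC)(CCCC)CCCC)C[C@H](O[Si](C)(C)C(C)(C)C)[C@H](C)C(=O)O1
F10 | step 5 | (4S,5R)-4-(tert-butyldimethylsilyloxy)-2-ethyl-5-methylcyclopent-2-en-1-one | CCC1=C[C@H](O[Si](C)(C)C(C)(C)C)[C@@H](C)C1=O
F11 | step 5 | (4S,5S)-4-(tert-butyldimethylsilyloxy)-2-ethyl-5-methylcyclopent-2-en-1-one | CCC1=C[C@H](O[Si](C)(C)C(C)(C)C)[C@H](C)C1=O
F12 | step 35 | seco hydroxy acid (C5–C6 joined; O34 hydroxyl and C32 acid free; 9-OSiEt3; 19,23-silylene) | CC[C@]1(/C=C/C(C)=C/[C@@](C)(O[Si](CC)(CC)CC)CC[C@@H](OC)[C@@H](C)[C@H]2O[Si](C(C)(C)C)(C(C)(C)C)O[C@@H]([C@H]2C)[C@@H]3OC(=CC3=O)CC(=O)O)C[C@H](O)[C@H](C)C(=O)O1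
A1 | alternative 1 | macrocycle with free C23 hydroxyl, C9 triethylsilyl ether and C19 4-methoxybenzyl ether | CC[C@]12/C=C/C(C)=C/[C@@](C)(O[Si](CC)(CC)CC)CC[C@@H](OC)[C@@H](C)[C@@H](OCc4ccc(OC)cc4)[C@H](C)[C@H](O)[C@@H]3OC(=CC3=O)CC(=O)O[C@@H](C1)[C@H](C)C(=O)O2
A2 | alternative 2 | isoxazole-bridged macrocycle | CC[C@]12/C=C/C(C)=C/[C@@](C)(O)CC[C@@H](OC)[C@@H](C)[C@@H](O[Si](C)(C)C(C)(C)C)[C@H](C)[C@H](O[Si](C)(C)C(C)(C)C)[C@H](O[Si](CC)(CC)CC)c3cc(on3)CC(=O)O[C@@H](C1)[C@H](C)C(=O)O2
A3 | alternative 3 | macrocyclic 1,3-enyne, tris(triethylsilyl) ether | CC[C@]12C#C/C(C)=C/[C@@](C)(O[Si](CC)(CC)CC)CC[C@@H](OC)[C@@H](C)[C@@H](O[Si](CC)(CC)CC)[C@H](C)[C@H](O[Si](CC)(CC)CC)[C@@H]3OC(=CC3=O)CC(=O)O[C@@H](C1)[C@H](C)C(=O)O2
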